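**Plan**

1. Retrosynthesis: the two phenol O–H are masked as methoxymethyl (MOM) ethers. The enolised 1,3-diketone O=C3–C4H=C5–OH of the heptadienone chain (C1–C2 = CH2CH2, C6=C7 = styryl) is read as an opened isoxazole ring: ring O1 is the enol oxygen on C5, ring N2 stands for the ketone oxygen on C3, and ring C3–C4–C5 is chain C3–C4–C5.
2. The isoxazole is cut by a retro (3+2) cycloaddition at C3–C4 (carbon–carbon) and O1–C5. This gives the nitrile oxide of a 3-arylpropanal oxime (C1–C3) and a terminal (E)-aryl enyne (C4–C7).
3. Both halves come from one enal, the MOM ether of coniferaldehyde: Corey–Fuchs homologation gives the enyne; C=C hydrogenation and oximation give the oxime.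
4. Forward: protect, branch, join the halves by copper-catalysed nitrile oxide–alkyne cycloaddition (the only ring formed, a temporary one), cleave N–O with Mo(CO)6, hydrolyse the enaminone, remove the MOM groups with acid.
5. Stereochemistry: there is no stereocentre. The (E)-C6=C7 alkene is bought with coniferaldehyde and never touched. The (Z)-enol is the chelated, thermodynamically preferred tautomer.

Key step: step 6

Remark: the target is drawn as one enol tautomer of a 1,3-diketone (dihydrocurcumin); the tautomers equilibrate freely, so the route is planned for the 1,3-dicarbonyl compound, which adopts the drawn chelated (Z)-enol.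

**Route**

Step 1
Reactants: 1 coniferaldehyde, (2E)-3-(4-hydroxy-3-methoxyphenyl)prop-2-enal
Product: 2 (2E)-3-[3-methoxy-4-(methoxymethoxy)phenyl]prop-2-enal
Conditions: MOMCl, K2CO3, acetone, 0 °C to rt
Reagents that add atoms: chloromethyl methyl ether (MOMCl), COCCl
Why: Williamson-type O-alkylation of the phenoxide, the only acidic site, should give the MOM acetal, which tolerates the organolithium, hydrogenation, chloramine and Mo(CO)6 steps and leaves with acid at the end.

Step 2
Reactants: 2 (2E)-3-[3-methoxy-4-(methoxymethoxy)phenyl]prop-2-enal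
Product: 3 4-[(1E)-4,4-dibromobuta-1,3-dien-1-yl]-2-methoxy-1-(methoxymethoxy)benzene
Conditions: CBr4, PPh3, Zn dust, CH2Cl2, rt (ylide preformed); then 2, 0 °C to rt
Reagents that add atoms: carbon tetrabromide, BrC(Br)(Br)Br
Why: First stage of the Corey–Fuchs reaction, a Wittig-type dibromoolefination of the enal by Ph3P=CBr2 made in the flask; the zinc variant keeps the medium nearly neutral, so the MOM ether and the (E)-alkene should survive.

Step 3
Reactants: 3 4-[(1E)-4,4-dibromobuta-1,3-dien-1-yl]-2-methoxy-1-(methoxymethoxy)benzene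
Product: 5 4-[(1E)-but-1-en-3-yn-1-yl]-2-methoxy-1-(methoxymethoxy)benzene, via lithium acetylide 4 (not isolated)
Conditions: n-BuLi (2.1 equiv), THF, −78 °C; then H2O
Reagents that add atoms: none
Why: Second stage of the Corey–Fuchs reaction: bromine–lithium exchange, Fritsch–Buttenberg–Wiechell rearrangement of the carbenoid and deprotonation give the acetylide, all at −78 °C and faster than ortho-lithiation beside the MOM ether, and the existing (E)-alkene is not involved.

Step 4
Reactants: 2 (2E)-3-[3-methoxy-4-(methoxymethoxy)phenyl]prop-2-enal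
Product: 6 3-[3-methoxy-4-(methoxymethoxy)phenyl]propanal
Conditions: H2 (1 atm), 5% Pd/C, EtOAc, rt, stopped after one equivalent of H2
Reagents that add atoms: none
Why: Heterogeneous catalytic hydrogenation on palladium saturates the conjugated C=C much faster than it reduces an aliphatic aldehyde in an aprotic solvent, and the aryl MOM ether is not hydrogenolysed.

Step 5
Reactants: 6 3-[3-methoxy-4-(methoxymethoxy)phenyl]propanal
Product: 7 3-[3-methoxy-4-(methoxymethoxy)phenyl]propanal oxime (E/Z mixture, used as such)
Conditions: NH2OH·HCl, NaOAc, EtOH/H2O, rt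
Reagents that add atoms: hydroxylamine hydrochloride, NO.Cl
Why: Oxime condensation in an acetate buffer mild enough for the MOM ether; the oxime geometry is irrelevant because both isomers lead to the same nitrile oxide.

Step 6
Reactants: 7 3-[3-methoxy-4-(methoxymethoxy)phenyl]propanal oxime; 5 4-[(1E)-but-1-en-3-yn-1-yl]-2-methoxy-1-(methoxymethoxy)benzene
Product: 10 3-{2-[3-methoxy-4-(methoxymethoxy)phenyl]ethyl}-5-{(E)-2-[3-methoxy-4-(methoxymethoxy)phenyl]ethenyl}-1,2-oxazole, via hydroximoyl chloride 8 (not isolated), via nitrile oxide 9 (not isolated)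
Conditions: 7, chloramine-T trihydrate (TsNClNa·3H2O, 1.05 equiv), tBuOH/H2O (1:1), rt, 5 min; then 5, CuSO4·5H2O (3 mol %), Cu turnings, pH about 6, rt
Reagents that add atoms: none
Why: Chloramine-T chlorinates the aldoxime to 8 and its sulfonamide anion then removes HCl to release nitrile oxide 9 at low concentration, while monovalent copper (formed from CuSO4 and Cu metal) converts the terminal C–H of 5 into a copper acetylide that adds to 9 stepwise through a six-membered cupracycle, which contracts to the 4-cuprated isoxazole and is protonated to 10. The closest known reaction type is the copper-catalysed nitrile oxide–alkyne cycloaddition (a metal-mediated Huisgen 1,3-dipolar cycloaddition) run in one pot from an aldoxime. The isoxazole ring closes as a formal (3+2) cycloaddition of the C–N–O dipole across the two alkyne carbons, forming the C3–C4 carbon–carbon bond (nitrile oxide carbon to the former terminal alkyne carbon) and the O1–C5 bond. No stereocentre is created and the (E)-alkene of 5 is a spectator. The step needs site selectivity for the alkyne over the styrene-type double bond and 3,5- over 3,4-regiochemistry, both secured because only the terminal alkyne can form the copper acetylide and the acetylide dictates that its copper-bearing carbon becomes C4. Dimerisation of 9 to the furoxan has to be outrun, which the slow release of 9 in the flask and the fast capture by the acetylide should achieve.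

Step 7
Reactants: 10 3-{2-[3-methoxy-4-(methoxymethoxy)phenyl]ethyl}-5-{(E)-2-[3-methoxy-4-(methoxymethoxy)phenyl]ethenyl}-1,2-oxazole
Product: 12 (4Z,6E)-5-hydroxy-1,7-bis[3-methoxy-4-(methoxymethoxy)phenyl]hepta-4,6-dien-3-one, via enaminone 11 (not isolated)
Conditions: Mo(CO)6 (1 equiv), MeCN/H2O, reflux; filtration through Celite; then 1 M aq HCl, THF, rt
Reagents that add atoms: water, O
Why: Reductive N–O cleavage of the isoxazole by zerovalent molybdenum in wet acetonitrile (Mo(CO)6-mediated isoxazole ring opening) gives the (Z)-β-enaminone without touching the conjugated alkene, and the vinylogous amide then hydrolyses in dilute acid far faster than the aryl MOM ethers cleave; isolating 12 allows molybdenum residues to be removed before the chelating free phenols and diketone are exposed.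

Step 8
Reactants: 12 (4Z,6E)-5-hydroxy-1,7-bis[3-methoxy-4-(methoxymethoxy)phenyl]hepta-4,6-dien-3-one
Product: 13 (4Z,6E)-5-hydroxy-1,7-bis(4-hydroxy-3-methoxyphenyl)hepta-4,6-dien-3-one (target, CID5372374)
Conditions: 3 M aq HCl, THF, 50 °C
Reagents that add atoms: none
Why: Acid-catalysed hydrolysis of the two aryl methoxymethyl acetals through oxocarbenium ions; curcuminoid β-diketones are stable in aqueous acid (unlike base), so the (E)-alkene and the chelated (Z)-enol should come through unchanged.

**Compound list**

1 | coniferaldehyde, (2E)-3-(4-hydroxy-3-methoxyphenyl)prop-2-enal | COc1cc(/C=C/C=O)ccc1O | starting material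
2 | (2E)-3-[3-methoxy-4-(methoxymethoxy)phenyl]prop-2-enal | COCOc1ccc(/C=C/C=O)cc1OC | intermediate
3 | 4-[(1E)-4,4-dibromobuta-1,3-dien-1-yl]-2-methoxy-1-(methoxymethoxy)benzene | COCOc1ccc(/C=C/C=C(Br)Br)cc1OC | intermediate
4 | lithium (3E)-4-[3-methoxy-4-(methoxymethoxy)phenyl]but-3-en-1-yn-1-ide (lithium acetylide of 5) | [Li]C#C/C=C/c1ccc(OCOC)c(OC)c1 | intermediate
5 | 4-[(1E)-but-1-en-3-yn-1-yl]-2-methoxy-1-(methoxymethoxy)benzene | C#C/C=C/c1ccc(OCOC)c(OC)c1 | intermediate
6 | 3-[3-methoxy-4-(methoxymethoxy)phenyl]propanal | COCOc1ccc(CCC=O)cc1OC | intermediate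
7 | 3-[3-methoxy-4-(methoxymethoxy)phenyl]propanal oxime (E/Z mixture, geometry not specified) | COCOc1ccc(CCC=NO)cc1OC | intermediate
8 | N-hydroxy-3-[3-methoxy-4-(methoxymethoxy)phenyl]propanimidoyl chloride (geometry not specified) | COCOc1ccc(CCC(Cl)=NO)cc1OC | intermediate
9 | 3-[3-methoxy-4-(methoxymethoxy)phenyl]propanenitrile oxide | COCOc1ccc(CCC#[N+][O-])cc1OC | intermediate
10 | 3-{2-[3-methoxy-4-(methoxymethoxy)phenyl]ethyl}-5-{(E)-2-[3-methoxy-4-(methoxymethoxy)phenyl]ethenyl}-1,2-oxazole | COCOc1ccc(CCc2cc(/C=C/c3ccc(OCOC)c(OC)c3)on2)cc1OC | intermediate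
11 | (1E,4Z)-5-amino-1,7-bis[3-methoxy-4-(methoxymethoxy)phenyl]hepta-1,4-dien-3-one | COCOc1ccc(CC/C(N)=C/C(=O)/C=C/c2ccc(OCOC)c(OC)c2)cc1OC | intermediate
12 | (4Z,6E)-5-hydroxy-1,7-bis[3-methoxy-4-(methoxymethoxy)phenyl]hepta-4,6-dien-3-one | COCOc1ccc(/C=C/C(O)=C/C(=O)CCc2ccc(OCOC)c(OC)c2)cc1OC | intermediate
13 | (4Z,6E)-5-hydroxy-1,7-bis(4-hydroxy-3-methoxyphenyl)hepta-4,6-dien-3-one | COc1cc(/C=C/C(O)=C/C(=O)CCc2ccc(O)c(OC)c2)ccc1O | target

**Totals and risks**

Total step count: 8. Longest linear sequence: 6 steps (steps 1, 2, 3, 6, 7, 8; the branch through steps 1, 4, 5, 6, 7, 8 is equally long).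

Step 6 is the most likely to fail. The aliphatic nitrile oxide may dimerise, the alkyne may homocouple oxidatively at copper, or the dipole may add to the styrene-type double bond before the copper-mediated union takes place. The fallback joins the same two halves at the same carbon–carbon bond by polar chemistry. It sets out from 5 and 6. Alkyne 5 is deprotonated with n-BuLi in THF at −78 °C to regenerate acetylide 4, which adds to aldehyde 6 to give the racemic propargylic alcohol (6E)-1,7-bis[3-methoxy-4-(methoxymethoxy)phenyl]hept-6-en-4-yn-3-ol F1. Oxidation with MnO2 in CH2Cl2 gives the ynone (6E)-1,7-bis[3-methoxy-4-(methoxymethoxy)phenyl]hept-6-en-4-yn-3-one F2. Conjugate addition of diethylamine in ethanol at the alkyne carbon remote from the carbonyl gives the push–pull enaminone (4E,6E)-5-(diethylamino)-1,7-bis[3-methoxy-4-(methoxymethoxy)phenyl]hepta-4,6-dien-3-one F3. Hydrolysis with 1 M aq HCl in THF returns the route at 12, so that steps 6 and 7 are both bypassed.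

Step 7 is the second risk. The N–O cleavage may stall, the low-valent molybdenum may reduce or complex the cross-conjugated dienone that is being formed, or metal residues may be carried into the chelating product. The fallback gives up the heterocycle and builds the diketone by aldol addition and oxidation. It sets out from 2 and 6. Addition of MeMgBr to enal 2 in THF at −78 °C gives the racemic allylic alcohol (3E)-4-[3-methoxy-4-(methoxymethoxy)phenyl]but-3-en-2-ol F4. MnO2 oxidation gives the enone (3E)-4-[3-methoxy-4-(methoxymethoxy)phenyl]but-3-en-2-one F5. Deprotonation at the methyl group with LiN(iPr)2 in THF at −78 °C gives the enolate lithium (3E)-4-[3-methoxy-4-(methoxymethoxy)phenyl]buta-1,3-dien-2-olate F6. Addition of F6 to aldehyde 6 gives the racemic aldol (1E)-5-hydroxy-1,7-bis[3-methoxy-4-(methoxymethoxy)phenyl]hept-1-en-3-one F7. Oxidation with Dess–Martin periodinane in CH2Cl2 comes back to the route at 12.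

Step 4 is the third risk. The hydrogenation may run on to reduce the aldehyde, or may stop with alkene left, so that a mixture is obtained. The fallback replaces the selective reduction by a redox detour. It sets out from 2. Exhaustive hydrogenation (H2, Pd/C, EtOAc) followed by NaBH4 in MeOH at 0 °C converges all material on the alcohol 3-[3-methoxy-4-(methoxymethoxy)phenyl]propan-1-ol F8. Selective oxidation with TEMPO (cat.) and PhI(OAc)2 in CH2Cl2 comes back to the route at 6.

**Further compounds**

F1 | step 6 | (6E)-1,7-bis[3-methoxy-4-(methoxymethoxy)phenyl]hept-6-en-4-yn-3-ol (racemic) | COCOc1ccc(CCC(O)C#C/C=C/c2ccc(OCOC)c(OC)c2)cc1OC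
F2 | step 6 | (6E)-1,7-bis[3-methoxy-4-(methoxymethoxy)phenyl]hept-6-en-4-yn-3-one | COCOc1ccc(CCC(=O)C#C/C=C/c2ccc(OCOC)c(OC)c2)cc1OC
F3 | step 6 | (4E,6E)-5-(diethylamino)-1,7-bis[3-methoxy-4-(methoxymethoxy)phenyl]hepta-4,6-dien-3-one | COCOc1ccc(CCC(=O)/C=C(\C=C\c2ccc(OCOC)c(OC)c2)N(CC)CC)cc1OC
F4 | step 7 | (3E)-4-[3-methoxy-4-(methoxymethoxy)phenyl]but-3-en-2-ol (racemic) | COCOc1ccc(/C=C/C(C)O)cc1OC
F5 | step 7 | (3E)-4-[3-methoxy-4-(methoxymethoxy)phenyl]but-3-en-2-one | COCOc1ccc(/C=C/C(C)=O)cc1OC
F6 | step 7 | lithium (3E)-4-[3-methoxy-4-(methoxymethoxy)phenyl]buta-1,3-dien-2-olate | [Li]OC(=C)/C=C/c1ccc(OCOC)c(OC)c1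
F7 | step 7 | (1E)-5-hydroxy-1,7-bis[3-methoxy-4-(methoxymethoxy)phenyl]hept-1-en-3-one (racemic) | COCOc1ccc(CCC(O)CC(=O)/C=C/c2ccc(OCOC)c(OC)c2)cc1OC
F8 | step 4 | 3-[3-methoxy-4-(methoxymethoxy)phenyl]propan-1-ol | COCOc1ccc(CCCO)cc1OC
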